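The numbers in the tables stem from a simulated flask with constants of no real substance, and the scatter is random.

- Along the time axis, the curve of intermediate C starts from zero behind intermediate B: Monday's run reads 3 % against 21 % at 1.50 h.

common to all: substrate 0.050 M

| flask | partner | remark | time |
|---|---|---|---|
| Monday's | 0.065 M | run made earlier |  |
| Friday's | 0.076 M | run made earlier |  |
| Tuesday's | 0.082 M | run made earlier |  |
| autumn | 0.0900 M |  | 20 h |
| winter | 0.0750 M |  | 20 h |

| run | time / h | intermediate B / % | substrate / % | intermediate A / % | product / % | intermediate C / % |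
|---|---|---|---|---|---|---|
| Monday's | 1.50 | 21 | 57 | 10 | 2 | 3 |
| Monday's | 3.00 | 30 | 37 | 12 | 4 | 15 |
| Monday's | 6.00 | 31 | 15 | 13 | 11 | 32 |
| Monday's | 10.0 | 24 | 4 | 9 | 15 | 52 |
| Monday's | 20.0 | 13 | 3 | 2 | 18 | 67 |
| Friday's | 4.00 | 26 | 29 | 10 | 10 | 25 |
| Friday's | 8.00 | 23 | 7 | 10 | 16 | 44 |
| Friday's | 12.0 | 18 | 3 | 10 | 18 | 55 |
| Friday's | 15.0 | 17 | 1 | 2 | 20 | 60 |
| Friday's | 20.0 | 6 | 3 | 6 | 22 | 67 |
| Tuesday's | 2.00 | 22 | 50 | 13 | 2 | 10 |
| Tuesday's | 5.00 | 26 | 17 | 12 | 13 | 34 |
| Tuesday's | 10.0 | 19 | 7 | 8 | 16 | 53 |
| Tuesday's | 15.0 | 8 | 0 | 3 | 19 | 62 |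
| Tuesday's | 20.0 | 10 | 0 | 1 | 21 | 70 |

(each reading ± 2 percentage points)

* which of these there is most of at the end, counted by the substrate in it, autumn (product / intermediate B / intermediate C / intermediate A)
* which of these there is most of at the end, counted by the substrate in it, winter (product / intermediate B / intermediate C / intermediate A)
* the largest of these amounts at the end, in percent of the substrate charged, autumn
* the largest of these amounts at the end, in percent of the substrate charged, winter

- candidate steps: substrate <-> intermediate A; partner + intermediate B <-> intermediate C; partner + intermediate A -> product; substrate -> intermediate B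

- The substrate falls first: Tuesday's 17 % at 5.00 h reads as a first-order constant of 0.354 h⁻¹, a half-life of 1.96 h.
- The crossing of C over B lies between 3.00 h and 6.00 h on Monday's run, and between 2.00 h and 5.00 h on Tuesday's.
- For the level, free partner is the charge minus the partner taken into C and product. C divided by B and by free partner then reads 229 M⁻¹, 354 M⁻¹ and 192 M⁻¹ at 20 h on Monday's, Friday's and Tuesday's runs, with mean 258 M⁻¹. This mean of readings is the end mass-action quotient, a value for that time: Monday's B reads 24 % at 10.0 h and less, 13 %, at 20 h.
- At 20 h in these runs, the pool of B plus C averages 77.7 % and C plus product 88.3 %. With free partner f, and both averages held, C is reckoned as the pool of B plus C times Qf/(1+Qf).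
- My reckoning gives autumn f = 0.0458 M and C 71.6 %; winter f = 0.0308 M and C 69.0 %.
- The forecast names intermediate C for autumn at 71 % and intermediate C for winter at 68.5 %, saying C “should stay dominant in both new runs”; my reckoning stands 0.60 percentage points and 0.50 points above it.
- The flasks give intermediate C at 70.2 % in autumn and intermediate C at 67.6 % in winter, so the forecast held. In autumn the substrate passed into A and B and stood at 4.76 % at 10.0 h; from then to 20.0 h, C rose from 57.3 % to 70.2 % while B fell from 14.7 % to 6.61 %. The end quotient comes to 240 M⁻¹ in autumn and 209 M⁻¹ in winter.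

    substrate ⇌ intermediate A (K = 1.20, k = 0.110 h⁻¹)
    partner + intermediate B ⇌ intermediate C (K = 400 M⁻¹, k = 4.30 M⁻¹ h⁻¹)
    partner + intermediate A → product (k = 2.70 M⁻¹ h⁻¹)
    substrate → intermediate B (k = 0.250 h⁻¹)

- A neighbour of autumn takes 0.085 M of substrate. With the same quotient and pool, a first pass gives C 61.7 %, and a second pass, with free partner reckoned from that C, gives 65.2 %. That flask gives 63.7 %.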